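**Retrosynthetic overview** (labdane numbering; ring A = C1–C5/C10 carbocycle, ring B = C5–C10, ring C = 19,20-lactone, ring D = 9,13-tetrahydrofuran, ring E = spiro 16,15-lactone)

1. Feature: C5 is the one-carbon bridge of the ring A/ring C 3-oxabicyclo[3.3.1]nonane and lies between quaternary C4 and C10; as a ketone it cannot enolise and is shielded, so it is joined to C6 carbonyl carbon to carbonyl carbon.
2. Target 31 ⇐ syn hydroboration of C5=C6 in 29 ⇐ reductive carbonyl coupling C5–C6 (ring B) of keto-aldehyde 27.
3. 27 ⇐ ozonolysis of 25 ⇐ ring C by hydroxymethylation at C10 and lactonisation of 23 ⇐ C9–C10 bond from ring D ketal 22 and ring A silyl enol ether 5.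
4. 22 ⇐ alkynol 20 ⇐ (R)-malic acid dioxolanone 16 (C13) + propargylic bromide 14 (C8 by Evans allylation); 5 ⇐ keto ester 1 (C4 by Koga methylation).
5. Ring order: A (bought), E, D, C, B.

Key step: step 17

Assumption: with L-valine tert-butyl ester and THF as added ligand the lithio-enamine methylation of step 2 is taken to give the (S)-keto ester; if the sense is the reverse, HMPA as ligand (or D-valine tert-butyl ester) is used with no other change.

**Step 1**
Reactants: 1 methyl 2-oxocyclohexane-1-carboxylate
Product: 2 methyl 2-{[(2S)-1-tert-butoxy-3-methyl-1-oxobutan-2-yl]amino}cyclohex-1-ene-1-carboxylate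
Conditions: L-valine tert-butyl ester, BF3·OEt2 (cat.), benzene, reflux, Dean–Stark
Reagents that add atoms: L-valine tert-butyl ester, CC(C)[C@H](N)C(=O)OC(C)(C)C
Why: Acid-catalysed condensation of the β-keto ester with the primary amine gives the hydrogen-bonded enamine (vinylogous carbamate), driven by azeotropic removal of water.

**Step 2**
Reactants: 2 valine enamine
Product: 4 methyl (S)-1-methyl-2-oxocyclohexane-1-carboxylate, via methylated imine 3 (not isolated)
Conditions: LiN(iPr)2, toluene, −78 °C; THF (ligand), MeI, −78 → −55 °C; then 1 M aq. HCl, rt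
Reagents that add atoms: iodomethane, CI
Why: Koga asymmetric alkylation: the lithio-enamine is chelated by the valine ester, whose isopropyl group and the added ligand leave one face of C4 open to iodomethane, and acid hydrolysis of the imine returns the ketone and the auxiliary.

**Step 3**
Reactants: 4 methyl (S)-1-methyl-2-oxocyclohexane-1-carboxylate
Product: 5 methyl (S)-1-methyl-2-(trimethylsilyloxy)cyclohex-2-ene-1-carboxylate
Conditions: Me3SiOTf, Et3N, CH2Cl2, 0 °C
Reagents that add atoms: trimethylsilyl triflate, C[Si](C)(C)OS(=O)(=O)C(F)(F)F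
Why: Soft enolisation; C4 is quaternary, so the silyl enol ether can only form toward C10.

**Step 4**
Reactants: 6 (S)-4-benzyl-3-propanoyl-1,3-oxazolidin-2-one; 7 allyl iodide
Product: 8 (S)-4-benzyl-3-[(R)-2-methylpent-4-enoyl]-1,3-oxazolidin-2-one
Conditions: NaN(SiMe3)2, THF, −78 °C; allyl iodide, −78 → −45 °C
Reagents that add atoms: none
Why: Evans alkylation: the chelated Z-sodium enolate is allylated on the face away from the benzyl group, which sets C8 as R.

**Step 5**
Reactants: 8 allylated imide
Product: 9 (R)-2-methylpent-4-en-1-ol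
Conditions: LiBH4, MeOH (1 equiv), Et2O, 0 °C
Reagents that add atoms: none
Why: Reductive cleavage of the imide at the exocyclic carbonyl gives the primary alcohol without touching C8 and returns the auxiliary.

**Step 6**
Reactants: 9 (R)-2-methylpent-4-en-1-ol
Product: 10 (R)-2-methylpent-4-enal
Conditions: Dess–Martin periodinane, NaHCO3, CH2Cl2, 0 °C → rt; filtered solution used directly
Reagents that add atoms: none
Why: Buffered Dess–Martin oxidation is non-basic, so the α-centre C8 should not epimerise, and the volatile aldehyde is carried on in solution.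

**Step 7**
Reactants: 10 (R)-2-methylpent-4-enal
Product: 11 (R)-1,1-dibromo-3-methylhexa-1,5-diene
Conditions: CBr4, PPh3, 2,6-lutidine, CH2Cl2, 0 °C
Reagents that add atoms: carbon tetrabromide, BrC(Br)(Br)Br
Why: Ramirez dibromo-olefination (first stage of the Corey–Fuchs sequence) by the ylide formed from CBr4 and PPh3, with the amine buffer protecting the α-centre.

**Step 8**
Reactants: 11 (R)-1,1-dibromo-3-methylhexa-1,5-diene
Product: 13 (R)-4-methylhept-6-en-2-yn-1-ol, via alkynyllithium 12 (not isolated)
Conditions: n-BuLi (2.1 equiv), THF, −78 °C; (CH2O)n, −78 °C → rt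
Reagents that add atoms: formaldehyde (from paraformaldehyde), C=O
Why: Second Corey–Fuchs stage: bromine–lithium exchange and Fritsch–Buttenberg–Wiechell rearrangement give the lithium acetylide (C9≡C11), which adds to formaldehyde to install C12.

**Step 9**
Reactants: 13 (R)-4-methylhept-6-en-2-yn-1-ol
Product: 14 (R)-7-bromo-4-methylhept-1-en-5-yne
Conditions: CBr4, PPh3, CH2Cl2, 0 °C
Reagents that add atoms: carbon tetrabromide, BrC(Br)(Br)Br
Why: Appel bromination of the primary propargylic alcohol by SN2 on the oxyphosphonium ion.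

**Step 10**
Reactants: 15 (R)-malic acid
Product: 16 2-[(2R,4R)-2-tert-butyl-5-oxo-1,3-dioxolan-4-yl]acetic acid
Conditions: t-BuCHO, TsOH·H2O (cat.), H2SO4 (cat.), pentane, reflux, Dean–Stark; crystallisation
Reagents that add atoms: pivalaldehyde, CC(C)(C)C=O
Why: Seebach acetalisation of the α-hydroxy acid unit; the cis-dioxolanone (tert-butyl cis to the acetic acid arm) is the thermodynamic, crystalline isomer, so the acetal centre is set by C13.

**Step 11**
Reactants: 16 dioxolanone acid; 14 (R)-7-bromo-4-methylhept-1-en-5-yne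
Product: 17 2-{(2R,4R)-2-tert-butyl-4-[(R)-4-methylhept-6-en-2-yn-1-yl]-5-oxo-1,3-dioxolan-4-yl}acetic acid
Conditions: LiN(SiMe3)2 (2.1 equiv), THF, −78 °C; 14, −78 → −30 °C
Reagents that add atoms: none
Why: Self-regeneration of stereocentres: the carboxylate–enolate dianion is alkylated by the reactive propargylic bromide anti to the tert-butyl group, so C12 takes the place of the former hydrogen and C13 is formed as R with net retention.

**Step 12**
Reactants: 17 alkylated dioxolanone acid
Product: 20 (R)-3-hydroxy-3-[(R)-4-methylhept-6-en-2-yn-1-yl]oxolan-2-one, via mixed anhydride 18 (not isolated), via hydroxyethyl dioxolanone 19 (not isolated)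
Conditions: i-BuOCOCl, N-methylmorpholine, THF, −15 °C; NaBH4, H2O, 0 °C; then TsOH·H2O (cat.), CH2Cl2, rt
Reagents that add atoms: none
Why: The mixed carbonic anhydride is reduced by borohydride far faster than the hindered dioxolanone and alkene and alkyne are untouched; acid then moves the acyl group to the new C15 hydroxyl (translactonisation to ring E) with loss of pivalaldehyde.

**Step 13**
Reactants: 20 alkynol lactone
Product: 22 (5R)-2-methoxy-2-[(R)-pent-4-en-2-yl]-1,7-dioxaspiro[4.4]nonan-6-one (both C9 anomers), via dihydrofuran 21 (not isolated)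
Conditions: PdCl2(MeCN)2 (5 mol %), MeOH, rt; Et3N quench
Reagents that add atoms: methanol, CO
Why: Utimoto-type cyclisation: the electrophilic palladium catalyst activates the alkyne for 5-endo-dig attack of the tertiary hydroxyl at C9 (ring D), and methanol adds to the cyclic enol ether to give the ketal, whose C9 configuration is irrelevant.

**Step 14**
Reactants: 22 ring D methyl ketal; 5 ring A silyl enol ether
Product: 23 methyl (1S)-1-methyl-2-oxo-3-{(2R,5R)-6-oxo-2-[(R)-pent-4-en-2-yl]-1,7-dioxaspiro[4.4]nonan-2-yl}cyclohexane-1-carboxylate (C10 epimers)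
Conditions: Me3SiOTf (0.2 equiv), CH2Cl2, −78 °C
Reagents that add atoms: none
Why: Mukaiyama-type ketal aldol: the silyl triflate ionises the ketal to the ring D oxocarbenium ion and the enol ether attacks it through C10; C9 is set by the face of attack, expected to be anti to the C16 carbonyl oxygen that lies over the other face, with moderate selectivity, so the C9 epimers are separated here, while C10 is not controlled because it is re-enolised in step 15.

**Step 15**
Reactants: 23 coupled ketone
Product: 25 (1S,5S)-1-methyl-5-{(2R,5R)-6-oxo-2-[(R)-pent-4-en-2-yl]-1,7-dioxaspiro[4.4]nonan-2-yl}-3-oxabicyclo[3.3.1]nonane-2,9-dione, via hydroxymethyl ketone 24 (not isolated)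
Conditions: LiN(iPr)2, THF, −78 °C; CH2O (g), −78 → −40 °C; sat. NH4Cl; then TsOH·H2O (cat.), benzene, 50 °C
Reagents that add atoms: formaldehyde (from cracked paraformaldehyde), C=O
Why: Aldol hydroxymethylation of the only possible enolate: formaldehyde adds axially at C10 on the face of the axial C19 ester (smaller than the C18 methyl in the 1,3-diaxial transition state), and only this cis adduct can close, diaxially, to the ring C lactone with loss of methanol, which fixes C10 relative to C4.

**Step 16**
Reactants: 25 bridged keto-lactone alkene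
Product: 27 (1S,5S)-1-methyl-5-{(2R,5R)-6-oxo-2-[(R)-4-oxobutan-2-yl]-1,7-dioxaspiro[4.4]nonan-2-yl}-3-oxabicyclo[3.3.1]nonane-2,9-dione, via ozonide 26 (not isolated)
Conditions: O3, CH2Cl2, −78 °C; PPh3, −78 °C → rt
Reagents that add atoms: ozone, [O-][O+]=O
Why: Ozonolysis of the only alkene and reduction of the ozonide give the C6 aldehyde; ketone, lactones and ether are inert.

**Step 17**
Reactants: 27 keto-lactone aldehyde
Product: 29 (4S,8R,9R,10S,13R)-9,13-epoxylabd-5-ene-19,20:16,15-diolide, via titanium pinacolate 28 (not isolated)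
Conditions: TiCl3(DME)1.5, Zn–Cu couple, DME, reflux 2 h; then 27 by syringe pump over 30 h, reflux
Reagents that add atoms: none
Why: Low-valent titanium made from TiCl3(DME)1.5 and Zn–Cu transfers single electrons to the C6 aldehyde and the C5 ketone, the two ketyl carbons join to the titanium 5,6-pinacolate 28, and at reflux the diolate is deoxygenated on the metal to the C5=C6 alkene. The closest known reaction is the intramolecular McMurry keto-aldehyde cyclisation to cycloalkenes. Ring B closes in a 6-exo mode by union of the two carbonyl carbons, which is the way to engage a ketone that lies between quaternary C4 and C10, cannot enolise and is screened against ylides and enolates. No stereocentre is formed, since the C5 and C6 centres of the pinacolate are erased on deoxygenation. The step needs ketone–aldehyde coupling ahead of the two lactone carbonyls and of intermolecular coupling: esters are reduced much more slowly by low-valent titanium, the 1,6-relation of the carbonyls favours ring closure, and slow addition keeps the substrate dilute. The new alkene is exocyclic to the bicyclo[3.3.1] unit, so no bridgehead strain opposes it.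

**Step 18**
Reactants: 29 5,6-alkene
Product: 31 (4S,5S,6R,8R,9R,10S,13R)-9,13-epoxy-6-hydroxylabdane-19,20:16,15-diolide, via alkylborane 30 (not isolated)
Conditions: BH3·THF, THF, 0 °C → rt; then NaBO3·4H2O, THF/H2O, rt
Reagents that add atoms: sodium perborate, [Na+].[O-]OB=O
Why: Hydroboration–oxidation: boron adds to the less substituted C6 and hydrogen to C5 in a syn four-centre addition from the ring C face, which is flanked only by the flat C19 carbonyl and one C20 hydrogen whereas the other face carries the axial C1 and C3 hydrogens and the C8 methyl; oxidation of the C–B bond goes with retention and perborate spares the lactones, giving 5S and 6R.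

**Compound list**
1 | methyl 2-oxocyclohexane-1-carboxylate | COC(=O)C1CCCCC1=O | starting material
2 | methyl 2-{[(2S)-1-tert-butoxy-3-methyl-1-oxobutan-2-yl]amino}cyclohex-1-ene-1-carboxylate | COC(=O)C1=C(N[C@@H](C(C)C)C(=O)OC(C)(C)C)CCCC1 | intermediate
3 | methyl (1S)-2-{[(2S)-1-tert-butoxy-3-methyl-1-oxobutan-2-yl]imino}-1-methylcyclohexane-1-carboxylate (methylated imine) | COC(=O)[C@@]1(C)CCCCC1=N[C@@H](C(C)C)C(=O)OC(C)(C)C | intermediate
4 | methyl (S)-1-methyl-2-oxocyclohexane-1-carboxylate | COC(=O)[C@@]1(C)CCCCC1=O | intermediate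
5 | methyl (S)-1-methyl-2-(trimethylsilyloxy)cyclohex-2-ene-1-carboxylate | COC(=O)[C@@]1(C)CCCC=C1O[Si](C)(C)C | intermediate
6 | (S)-4-benzyl-3-propanoyl-1,3-oxazolidin-2-one | CCC(=O)N1[C@@H](Cc2ccccc2)COC1=O | starting material
7 | allyl iodide (3-iodoprop-1-ene) | C=CCI | starting material
8 | (S)-4-benzyl-3-[(R)-2-methylpent-4-enoyl]-1,3-oxazolidin-2-one | C=CC[C@@H](C)C(=O)N1[C@@H](Cc2ccccc2)COC1=O | intermediate
9 | (R)-2-methylpent-4-en-1-ol | OC[C@H](C)CC=C | intermediate
10 | (R)-2-methylpent-4-enal | O=C[C@H](C)CC=C | intermediate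
11 | (R)-1,1-dibromo-3-methylhexa-1,5-diene | BrC(Br)=C[C@H](C)CC=C | intermediate
12 | [(R)-3-methylhex-5-en-1-yn-1-yl]lithium (alkynyllithium) | [Li]C#C[C@H](C)CC=C | intermediate
13 | (R)-4-methylhept-6-en-2-yn-1-ol | OCC#C[C@H](C)CC=C | intermediate
14 | (R)-7-bromo-4-methylhept-1-en-5-yne | BrCC#C[C@H](C)CC=C | intermediate
15 | (R)-malic acid | O[C@H](CC(=O)O)C(=O)O | starting material
16 | 2-[(2R,4R)-2-tert-butyl-5-oxo-1,3-dioxolan-4-yl]acetic acid (cis) | OC(=O)C[C@H]1O[C@@H](C(C)(C)C)OC1=O | intermediate
17 | 2-{(2R,4R)-2-tert-butyl-4-[(R)-4-methylhept-6-en-2-yn-1-yl]-5-oxo-1,3-dioxolan-4-yl}acetic acid | OC(=O)C[C@@]1(CC#C[C@H](C)CC=C)O[C@@H](C(C)(C)C)OC1=O | intermediate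
18 | isobutyl carbonic mixed anhydride of 17 | CC(C)COC(=O)OC(=O)C[C@@]1(CC#C[C@H](C)CC=C)O[C@@H](C(C)(C)C)OC1=O | intermediate
19 | hydroxyethyl dioxolanone (primary alcohol from 17) | OCC[C@@]1(CC#C[C@H](C)CC=C)O[C@@H](C(C)(C)C)OC1=O | intermediate
20 | (R)-3-hydroxy-3-[(R)-4-methylhept-6-en-2-yn-1-yl]oxolan-2-one | O=C1OCC[C@]1(O)CC#C[C@H](C)CC=C | intermediate
21 | (5R)-2-[(R)-pent-4-en-2-yl]-1,7-dioxaspiro[4.4]non-2-en-6-one (dihydrofuran) | C[C@H](CC=C)C1=CC[C@]2(CCOC2=O)O1 | intermediate
22 | (5R)-2-methoxy-2-[(R)-pent-4-en-2-yl]-1,7-dioxaspiro[4.4]nonan-6-one, both C9 anomers | COC1(CC[C@]2(CCOC2=O)O1)[C@H](C)CC=C | intermediate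
23 | methyl (1S)-1-methyl-2-oxo-3-{(2R,5R)-6-oxo-2-[(R)-pent-4-en-2-yl]-1,7-dioxaspiro[4.4]nonan-2-yl}cyclohexane-1-carboxylate, C10 epimers | COC(=O)[C@@]1(C)CCCC(C1=O)[C@@]1(CC[C@]2(CCOC2=O)O1)[C@H](C)CC=C | intermediate
24 | C10-hydroxymethyl derivative of 23, CH2OH cis to the ester | COC(=O)[C@@]1(C)CCC[C@@](CO)(C1=O)[C@@]1(CC[C@]2(CCOC2=O)O1)[C@H](C)CC=C | intermediate
25 | (1S,5S)-1-methyl-5-{(2R,5R)-6-oxo-2-[(R)-pent-4-en-2-yl]-1,7-dioxaspiro[4.4]nonan-2-yl}-3-oxabicyclo[3.3.1]nonane-2,9-dione | C[C@H](CC=C)[C@]1(CC[C@]2(CCOC2=O)O1)[C@]12CCC[C@](C)(C(=O)OC1)C2=O | intermediate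
26 | ozonide (1,2,4-trioxolane) of 25 | C[C@H](CC1OCOO1)[C@]1(CC[C@]2(CCOC2=O)O1)[C@]12CCC[C@](C)(C(=O)OC1)C2=O | intermediate
27 | (1S,5S)-1-methyl-5-{(2R,5R)-6-oxo-2-[(R)-4-oxobutan-2-yl]-1,7-dioxaspiro[4.4]nonan-2-yl}-3-oxabicyclo[3.3.1]nonane-2,9-dione (key-step precursor) | C[C@H](CC=O)[C@]1(CC[C@]2(CCOC2=O)O1)[C@]12CCC[C@](C)(C(=O)OC1)C2=O | intermediate
28 | titanium 5,6-pinacolate, written as the monomeric diolate, C5 and C6 configuration open | C[C@@H]1CC(O5)C2(O[Ti]5)[C@]3(CCC[C@]2(C)C(=O)OC3)[C@@]12CC[C@]1(CCOC1=O)O2 | intermediate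
29 | (4S,8R,9R,10S,13R)-9,13-epoxylabd-5-ene-19,20:16,15-diolide (key-step product) | C[C@@H]1CC=C2[C@]3(CCC[C@]2(C)C(=O)OC3)[C@@]12CC[C@]1(CCOC1=O)O2 | intermediate
30 | C6 alkylborane of 29 (boron at C6, hydrogen at C5, both on the ring C face) | C[C@@H]1C[C@@H](B)[C@H]2[C@]3(CCC[C@]2(C)C(=O)OC3)[C@@]12CC[C@]1(CCOC1=O)O2 | intermediate
31 | (4S,5S,6R,8R,9R,10S,13R)-9,13-epoxy-6-hydroxylabdane-19,20:16,15-diolide | C[C@@H]1C[C@@H](O)[C@H]2[C@]3(CCC[C@]2(C)C(=O)OC3)[C@@]12CC[C@]1(CCOC1=O)O2 | target

**Step count:** 18 steps in total. Longest linear sequence: 14 steps (6 → 31 through steps 4–9 and 11–18).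

**Steps most likely to fail**

Step 14. The faces of the ring D cation are told apart only weakly by the C13 spiro centre and by C8 (methyl against CH2), and a Felkin-type bias from C8 would oppose the needed sense, so attack may be unselective or favour the 9-epimer. The cation may also lose a proton toward C8 before it is captured, which would erode that centre. The fallback sets out from 22 and 5 and returns to 23. The coupling is run without demand on selectivity and ring D is re-formed by conjugate addition. The unwanted 9-epi ketone F1 is warmed with DBU in toluene, so that β-elimination of the C13 alkoxide from the C5 enolate opens ring D to the ring-opened C9=C10 enone F2. Camphorsulfonic acid in CH2Cl2 then recloses ring D by 5-exo oxa-Michael addition of the C13 hydroxyl. The resulting mixture of 23 and F1 is separated and the cycle repeated, so that the material converges on 23.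

Step 17. Deoxygenation of a pinacolate that sits between two quaternary carbons may stall at the diol stage, and long exposure to low-valent titanium at reflux may reduce the aldehyde or attack a lactone carbonyl. The fallback sets out from 27 and returns to 29, and keeps the reductive C5–C6 carbonyl coupling but divides it into two stages. SmI2 in THF with t-BuOH at −78 °C → rt gives the cis-5,6-diol F4 by ketyl–carbonyl pinacol cyclisation, and lactones are inert to this reagent. Thiocarbonyldiimidazole in hot toluene then gives the cyclic thionocarbonate F5, and Corey–Winter elimination with P(OMe)3 at reflux gives 29.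

Step 15. The lithium enolate of 23 carries the ring D oxygen in the β-position and may open ring D by β-elimination before it meets formaldehyde. Deprotonation next to quaternary C9 may also be slow, and chelation of lithium by the C19 ester may turn the aldol toward the face that cannot lactonise. The fallback sets out from 23 and returns to 25, and avoids the free enolate. Me3SiOTf and Et3N in CH2Cl2 give the trimethylsilyl enol ether F3. Aqueous formaldehyde with Yb(OTf)3 (10 mol %) in THF/H2O at rt then hydroxymethylates C10 through an open transition state to 24. TsOH in warm benzene closes ring C to 25.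

**Further compounds**
F1 | step 14 | 9-epi ketone, the C9 epimer of 23 | COC(=O)[C@@]1(C)CCCC(C1=O)[C@]1(CC[C@]2(CCOC2=O)O1)[C@H](C)CC=C
F2 | step 14 | ring-opened C9=C10 enone with free C13 hydroxyl | COC(=O)[C@@]1(C)CCCC(=C(CC[C@@]2(O)CCOC2=O)[C@H](C)CC=C)C1=O
F3 | step 15 | trimethylsilyl enol ether of 23 (C5–O–Si, C5=C10) | COC(=O)[C@@]1(C)CCCC(=C1O[Si](C)(C)C)[C@@]1(CC[C@]2(CCOC2=O)O1)[C@H](C)CC=C
F4 | step 17 | cis-5,6-diol (pinacol of 27) | C[C@@H]1CC(O)C2(O)[C@]3(CCC[C@]2(C)C(=O)OC3)[C@@]12CC[C@]1(CCOC1=O)O2
F5 | step 17 | cyclic 5,6-thionocarbonate of F4 | C[C@@H]1CC(O5)C2(OC5=S)[C@]3(CCC[C@]2(C)C(=O)OC3)[C@@]12CC[C@]1(CCOC1=O)O2
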